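The vessel holds starting material and reagent at 1.00 equiv, with a trace of initiator, and each turn of the first chain carrier on reagent makes one product, so percentages of starting material also count reagent.

the same everywhere: starting material 0.20 M; initiator 1 mol%
- alpha: reagent 1 equiv; temperature 25 °C; the very flask that is asked about, followed so far
- epsilon: reagent 0.50 equiv; temperature 20 °C; run made earlier
- flask: reagent 1.00 equiv; temperature 25 °C; time 5.0 h

| run | time / h | product / % |
|---|---|---|
| alpha | 0.250 | 9.6 |
| alpha | 0.833 | 18.9 |
| alpha | 1.33 | 26.3 |
| alpha | 2.00 | 32.4 |
| alpha | 3.00 | 37.3 |
| epsilon | 0.333 | 2.8 |
| epsilon | 0.833 | 5.9 |
| epsilon | 1.50 | 10.5 |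
| epsilon | 2.50 | 13.4 |
| epsilon | 4.00 | 18.7 |

(standard deviation of a reading: 1 percentage point)

- percentages count the starting material that a species holds: one ended chains B counts as two
- product taken out counts as made
- reactions considered so far: 2 first chain carrier -> ended chains B; 2 second chain carrier -> ended chains A; reagent + first chain carrier -> product + second chain carrier; reagent <-> dormant form; starting material + second chain carrier -> by-product + first chain carrier; starting material + initiating radical -> capped initiator + first chain carrier; initiator -> 2 initiating radical
- additions bring no volume worth counting

- Wednesday's: change nothing and wait 10 h more
- Friday's: at 5.0 h raise the temperature by 15 K, then wait 10 h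
- Sunday's: at 5.0 h take out 90% of the product then present, then wait 10 h
- Monday's: at 5.0 h add reagent, 50.0% of the amount charged, then wait 10 h

1. product, in percent of the starting material first charged, at 5.0 h
2. the option that brings most further product ("none" if no option brings more than 2 percentage points) (Wednesday's / Friday's / Sunday's / Monday's / none)
3. product present, with what was taken out counted in, in percent of the starting material first charged, after Wednesday's
4. product present, with what was taken out counted in, in percent of the starting material first charged, after Monday's

Two rates in the alpha run, which is this flask followed so far, can be compared. At the first reading, with free reagent near its charge, product grows at about 0.384 /h, a reading with its scatter of 1 percentage point. This is a pseudo-first-order chain constant, assumed steady here. Between the last two readings product grows at 0.0490 /h, so free reagent there stands near 12.8% of its charge. Product meanwhile stands near 34.9%, so the reagent lost, 87.2%, is more than product made. The rest has presumably gone to the dormant form. The carried quantity is therefore the branching share, the part of lost reagent that ends as product: 39.9%. Both exits are first order in free reagent, so the comparison should not drift while the chain holds.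

Each setting then follows by hand. Reckoned one way, with the return from the dormant form left out, product by 5.0 h stands near 39.6%. Wednesday's adds whatever returns from the dormant form, which the readings cannot size. Friday's heat acts on that same return, again without a number from these runs. Product stands on the left of no listed step, so Sunday's should equal waiting. Monday's fresh 50.0% splits by the same share, giving about 59.9%.

The forecast gave 41%, 42%, 43% and none, holding that “the stall comes from initiator running out”, and at Monday's it differs from the reckoning here.

The flask gives 39.6% at 5.0 h and 44.7% after Wednesday's. Monday's brings most, reaching 65.7%, a gain of 26 points, against 21 points for Friday's and 5.1 points for Sunday's. At 5.00 h free reagent stands at 3.01% of its charge. The branching share on the addition gives 20 points, and waiting alone brings 5.1 points beside it.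

    2 first chain carrier → ended chains B (k = 9.00 × 10⁷ /M/s, Ea = 13.0 kJ/mol)
    2 second chain carrier → ended chains A (k = 8.50 × 10⁶ /M/s, Ea = 18.0 kJ/mol)
    reagent + first chain carrier → product + second chain carrier (k = 15000 /M/s, Ea = 22.0 kJ/mol)
    reagent ⇌ dormant form (K = 24.0, k = 1.40 × 10⁻⁴ /s, Ea = 89.0 kJ/mol, ΔH = −12.0 kJ/mol)
    starting material + second chain carrier → by-product + first chain carrier (k = 3.40 × 10⁵ /M/s, Ea = 20.0 kJ/mol)
    starting material + initiating radical → capped initiator + first chain carrier (k = 1.30 × 10⁶ /M/s, Ea = 21.0 kJ/mol)
    initiator → 2 initiating radical (k = 1.60 × 10⁻⁶ /s, Ea = 114 kJ/mol)
    (constants at 25 °C)

With 4 mol% of initiator, chains ending in pairs raise the chain constant by the root of the loading, 2.00 times, while the dormant exit stays, so the share becomes 57.1%. That neighbour gives 57.5% at 5.0 h.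

Readings and results were generated by integration with constants of no real substance.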